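All runs come from a simulation with made-up constants; the scatter is artificial.

3 questions stood before me, on two flasks.

| setting | Monday's | Saturday's | north-west | west |
|---|---|---|---|---|
| substrate | 48 mM | 48 mM | 48 mM | 48 mM |
| reagent | 40 mM (fed, over 12 h) | 100 mM (fed, over 12 h) | 30.0 mM (fed, over 12 h) | 86.4 mM (fed, over 12 h) |
| temperature | −10 °C | 12 °C |  |  |
| remark | run made earlier | run made earlier | at 20 °C throughout | at −20 °C until 12 h, from then on at 20 °C |
| time |  |  | 20 h | 20 h |

| run | time / h | target / % | side product / % |
|---|---|---|---|
| Monday's | 1.00 | 7.5 | 0 |
| Monday's | 2.00 | 14.0 | 1.8 |
| Monday's | 4.00 | 26.0 | 1.8 |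
| Monday's | 6.00 | 38.7 | 0 |
| Monday's | 12.0 | 63.3 | 4.1 |
| Saturday's | 0.833 | 13.6 | 0 |
| Saturday's | 1.50 | 25.7 | 0.1 |
| Saturday's | 2.50 | 39.1 | 3.6 |
| Saturday's | 3.00 | 46.1 | 4.3 |
| Saturday's | 4.00 | 58.7 | 8.7 |

(each reading ± 1 percentage point)

- which one finishes higher in share of target in all that became target or side product ("neither" within 2 percentage points) (north-west / west / neither)
- share of target in all that became target or side product, north-west
- share of target in all that became target or side product, west

- candidate steps: substrate <-> intermediate + leaving ligand; reagent + intermediate -> target; leaving ligand + target -> side product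

Each target formed has freed one leaving ligand, and side product consumes one of each. So I set c(target) ≈ c(leaving ligand) = c, and side product grows as k times c squared.

I read k from each run's last reading. There c had climbed nearly in a line, so the mean of c squared is a third of its end value squared. Squaring the mean of c would give a quarter, and k would come out 1.33 times too high. Saturday's run read 0.00395 /mM/h, and Monday's read 5.33 × 10⁻⁴ /mM/h. A straight line in ln k against temperature gave 0.00817 /mM/h, my estimate of the pairwise decay constant of target at 20 °C.

In west I reckoned as if the whole 48 mM stood as target from 12 h on, with reagent in excess. The share then falls to one over (one plus k·c·t). In north-west, reagent is the limiting reagent. I let the feed balance the decay at a plateau, the square root of feed rate over k, let that plateau decay after the feed, and took the share against the reagent charge.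

For the ceiling I kept Saturday's k, read in a colder flask. For the floor I raised Saturday's reading and lowered Monday's by one scatter each.

| k taken | k | west | north-west |
|---|---|---|---|
| ceiling | 0.00395 /mM/h | 39.8% | 46.8% |
| middle | 0.00817 /mM/h | 24.2% | 27.2% |
| floor | 0.0105 /mM/h | 19.9% | 22.4% |

My middle row put north-west ahead by 3 percentage points, against a margin of 2 points. But a plateau is approached from below, so the north-west figures lean high, and I committed to the middle row's figures and, on that lean, to neither.

The forecast said neither, with 31% for north-west and 32% for west: “The two scale together with k, so: neither.” Both its figures stand inside my brackets, above my middle row.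

The flasks gave neither: north-west 22.3%, west 22.4%. West stands inside its bracket, north-west at its floor.

    substrate ⇌ intermediate + leaving ligand (K = 0.00163 M, k = 3.49 × 10⁻⁴ /min, Ea = 90.0 kJ/mol, ΔH = −13.0 kJ/mol)
    reagent + intermediate → target (k = 70.5 /M/min, Ea = 39.0 kJ/mol)
    leaving ligand + target → side product (k = 0.00155 /M/min, Ea = 71.0 kJ/mol)
    (constants at −20 °C)

West had not come to rest at 20 h. It still held target at 22.4% of the substrate charged and leaving ligand at 10.7 mM, and the half-life of that ligand by the path to side product was 7.0 h. My constant, run on to ten times the time, gives west a share of 1.34%, and the computed flask gives 1.18%. Started from the target and ligand that stood in north-west at the end of the feed, the constant gives 15.4% target at 20 h, where that flask held 13.9%. Left ten times as long, north-west's share falls to 0.0450%.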